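## Structural features

The target is a sesquineolignan built on a central benzene ring. That ring is fused to a 2,3-dihydrobenzofuran (O1, C2, C3, C3a–C7a) and is linked through the C6 methylene arm to C4 of a tetrahydrofuran. The dihydrobenzofuran has two adjacent stereocentres, C2 (S, 4-hydroxy-3-methoxyphenyl) and C3 (R, hydroxymethyl), trans to each other. The tetrahydrofuran has three in a row, C2 (R, 3-hydroxy-4-methoxyphenyl), C3 (S, hydroxymethyl) and C4 (S, the arm), 2,3-trans and 3,4-cis. The two sets are separated by the CH2–arene spacer, so neither can control the other and each must be set in absolute terms. Both benzylic ring C–O bonds (tetrahydrofuran O1–C2, para to OMe; dihydrobenzofuran O1–C2, para to OH) ionise in acid and can be hydrogenolysed. Once the electron-rich central ring exists, a cation at tetrahydrofuran C2 can be captured irreversibly by C5 or C7 to give an aryltetralin. The real difficulty is the central ring: oxygens at C4 and C7a meta to each other, the side-chain carbon C3 attached at C3a between them, and the arm at C6. The ring is locally symmetric (both oxygens are ortho to C3a and meta to C6), and the key step uses this pattern: C7a is a ketene carbonyl carbon, C3a and C4 are the two carbons of a siloxyalkyne, and C5–C6–C7 with the arm on C6 come from a 3-substituted cyclobutenone.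

## Logic of the disconnections

36 ⇐ 35 ⇐ 34 ⇐ 33. Only heteroatom bonds are cut: the two O–CH2Ph bonds, the O–CH3 bond at C4 and the two O–Si bonds. They come last because the phenol oxygens must be inert through enolate, hydride, organolithium and thermal steps, and because the C4 oxygen leaves the key step as a silyl ether. The skeleton is not simplified, but the order is fixed: the C4 phenol is methylated in 34 while it is the only acidic hydroxyl. The forward steps must stop hydrogenolysis at the aryl benzyl ethers and leave both benzylic ring ethers alone.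

33 ⇐ 32. The O1–C2 bond of the dihydrobenzofuran is cut. C2 is benzylic and para to an ether oxygen, so the bond can be made by ionisation, and the configuration at C2 then follows from C3; only C3 has to be carried. The five-membered ring is reduced to a phenol next to a 1,3-dioxane that protects both side-chain oxygens. The forward step must ionise C4 of the dioxane without letting the tetrahydrofuran open and alkylate the central ring, so it is run cold, briefly and without a protic solvent.

32 ⇐ 18 + 28. Three bonds of the central ring are cut: C7a–C3a, C4–C5 and C7a–C7. This is where the oxygenation pattern is hardest to reach by substitution and easiest to reach by construction. The cut divides the molecule into two halves of similar size, each already carrying its own stereocentres. The forward step needs one regiochemistry in the union of ketene and alkyne, partners free of hydroxyl groups, and a medium that leaves the propargylic stereocentre of 28 (the future C3) untouched.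

18 ⇐ 17 ⇐ 14 + 16 (from 15). After the two C–Cl bonds, the two ring bonds formed when a ketene adds to an alkyne are cut. This is the dependable entry to a cyclobutenone with a single substituent at C3, and it reduces the four-membered ring to a propargyl group on the tetrahydrofuran. The terminal alkyne carbon must bond to the ketene carbonyl carbon, and the zinc salts must not attack the silyl ether or the benzylic ether.

14 ⇐ 13 ⇐ 12 ⇐ 10. After the O–Si bond, the O1–C2 bond of the tetrahydrofuran is cut, and the two primary alcohols of 12 are traced to the lactone of 10. The ring is closed this early on purpose: 12 has no nucleophilic arene, so the benzylic cation can only be captured by oxygen. Three contiguous stereocentres are reduced to the two of a trans-disubstituted butyrolactone; C2 follows from them under equilibrating conditions, so the carbinol centre of 10 and 12 need not be defined. The forward step must favour the five-membered ring over the oxetane and give the 2,3-trans isomer.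

10 ⇐ 8 + 9. The bond between lactone C3 and the carbinol carbon (the future C2–C3 bond of the tetrahydrofuran) is cut. An aldol addition makes it, and the C4 substituent of 8 sends the aldehyde to the opposite face. The aromatic part is split off as a simple aldehyde. Enolisation must be the only deprotonation, which is why the alkyne carries silicon until 11.

8 ⇐ 6 ⇐ 4 + 5, and 4 ⇐ 1 + 2. The future C3–C4 bond of the tetrahydrofuran is cut at the stage of an imide enolate alkylation, where auxiliary 2 sets C4. Everything is reduced to a five-carbon acid, a two-carbon electrophile and a recoverable auxiliary. The R-configured auxiliary is needed for the (S) centre, and the hydride must reduce the imide while sparing the ester.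

28 ⇐ 25 ⇐ 24 ⇐ 22 ⇐ 21 ⇐ 19 + 20. The O–Si and O–C(sp) bonds are cut first, the alkyne is traced to an aldehyde carbon, the aldehyde to a vinyl group, and finally the C1–C2 bond of 21 is cut. Compound 20 delivers the vinyl group and the hydroxymethyl branch in one catalytic enantioselective step. The anti diastereomer is the one wanted: its C2 is already the future C3 of the dihydrobenzofuran and its carbinol carbon has the configuration of the future C2, so the dioxane in 22–32 is the cis (4S,5R) isomer. A trans-dioxane made by base epimerisation of 24 was considered and dropped, for three reasons: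
- a 5-substituent on a 1,3-dioxane is expected to have only a small equatorial preference, so the equilibrium would not be clean;
- the enolate can expel a ring oxygen;
- the benzylic centre is re-set in step 16 in any case.

The forward steps must therefore keep 24 from epimerising, so it is homologated without base.

## Other disconnections considered

Alternative 1: The cut is at the bond from tetrahydrofuran C4 to the arm carbon and at the C2–C3 bond of the tetrahydrofuran. In the forward step the lithiated bis(phenylthio)acetal A3 adds in a conjugate sense to the menthyloxy butenolide A2, anti to the menthyloxy group, and the lactone enolate is trapped in the same flask by the silylated aldehyde A4 to give A1.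
- In favour: three components are joined in one operation, and two ring stereocentres are fixed relative to a chiral-pool acetal carbon.
- Against: A3 already contains the dihydrobenzofuran and the central ring, so the hardest problem, the oxygenation pattern with its one-carbon arm, is moved and not solved. After the key step the two C–S bonds must be removed reductively over Ni (Raney type) in the presence of benzylic C–O bonds. The acetal and lactone carbons must be reduced, and the tetrahydrofuran closed by benzylic ionisation while the nucleophilic central ring is present.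
- Comparison: on stereocontrol of the tetrahydrofuran it is the equal or the better of the chosen plan, which needs an auxiliary and two substrate-controlled steps. On post-coupling step count it is about equal. On structure and mechanism it is weaker, because the arene must be made elsewhere and the ionising ring closure comes when Friedel–Crafts capture is possible; in the chosen plan that closure (step 6) precedes the arene.

Alternative 2: The cut is the O1–C2 bond of the tetrahydrofuran, made last. In the forward step DDQ abstracts hydride from the benzylic CH2 para to the methoxy group of diol A6, and the 1,4-related primary hydroxyl captures the cation to give the bis(aryl acetate) A5.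
- In favour: no pre-oxidised benzylic carbon is needed, and the acid-labile tetrahydrofuran is not carried through the synthesis. The closure is oxidative and not acid-mediated, and the aryl acetates come off with mild base. On these two points, no Brønsted or Lewis acid late and no hydrogenolysis, it is better than the chosen plan. The arm CH2 is meta to both ring oxygens and should not compete for hydride loss.
- Against: the same cation can be captured by C5 or C7 of the resorcinol-type ring in a six-membered Friedel–Crafts closure, the expected competing path for a dibenzylbutane with an electron-rich second ring. The product has a more oxidisable benzylic C–H than the substrate, so over-oxidation threatens. A6 still needs both stereocentres and the complete dihydrobenzofuran.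
- Comparison: the end game is shorter, but the synthesis as a whole is not, since A6 and its arene are no easier than 18 and 28. Mechanistically the selectivity between O- and C-capture is less secure than the pericyclic cascade of the chosen plan.

Alternative 3: The cut is the C3–C3a bond of the dihydrobenzofuran, formed by ring contraction. In the forward step PhI(OAc)2 (a trivalent iodine reagent) with H2SO4 in trimethyl orthoformate converts flavanone A8 into its enol ether and iodinates C3. Aryl carbon C4a then migrates from C4 to C3 with loss of iodobenzene, giving the trans ester A7 with C4 expelled as the methyl ester.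
- In favour: the central ring is bought with its oxygens in place, the trans ring follows from C2 by substrate control (equal to the chosen plan), and the strongly acidic step is run before any tetrahydrofuran is present. That last point is better than the chosen plan, whose acid step 16 has the tetrahydrofuran in the molecule.
- Against: the C6 oxygen must be turned into the C–C bond to the arm (debenzylation, sulfonylation, sp2–sp3 cross-coupling with a tetrahydrofuranylmethyl metal), and the ester must be reduced. In the acidic oxidising medium an electron-rich 2-aryl group invites the competing 2,3-aryl shift, and reversible opening of the pyranone ring would erode the C2 configuration.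
- Comparison: structurally it solves the arene cheaply but pays with a late C–O to C–C exchange. It is still convergent, but by my count it is longer than the chosen plan, and its key step is the more hazardous for this substitution pattern.

Key step: step 15

Assumption: the iridium catalyst of step 10 built from (S)-SEGPHOS is taken to deliver the (1S,2R) diol; if the sense of induction is the reverse, (R)-SEGPHOS is used and nothing else changes.

## Route

Step 1
Reactants: 1 5-(trimethylsilyl)pent-4-ynoic acid; 2 (4R)-4-benzyl-1,3-oxazolidin-2-one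
Product: 4 (4R)-4-benzyl-3-[5-(trimethylsilyl)pent-4-ynoyl]-1,3-oxazolidin-2-one, via mixed pivalic anhydride 3 (not isolated)
Conditions: t-BuCOCl, Et3N, THF, −20 °C; then 2, LiCl, −20 °C → rt
Reagents that add atoms: none
Why: N-acylation of the LiCl-activated oxazolidinone by the mixed anhydride, the standard loading of an Evans auxiliary; attack occurs at the less hindered carbonyl of 3. No stereocentre is formed, and the C-silyl group removes the acidic alkyne hydrogen for the enolate steps ahead.

Step 2
Reactants: 4 (4R)-4-benzyl-3-[5-(trimethylsilyl)pent-4-ynoyl]-1,3-oxazolidin-2-one; 5 tert-butyl bromoacetate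
Product: 6 tert-butyl (3S)-3-{[(4R)-4-benzyl-2-oxo-1,3-oxazolidin-3-yl]carbonyl}-6-(trimethylsilyl)hex-5-ynoate
Conditions: NaN(SiMe3)2, THF, −78 °C; then 5, −78 → −40 °C
Reagents that add atoms: none
Why: Evans alkylation: the chelated (Z)-sodium enolate is alkylated on the face opposite the benzyl group of the (R)-auxiliary, which sets the future tetrahydrofuran C4 as (S). The imide α-hydrogens are by far the most acidic in 4.

Step 3
Reactants: 6 tert-butyl (3S)-3-{[(4R)-4-benzyl-2-oxo-1,3-oxazolidin-3-yl]carbonyl}-6-(trimethylsilyl)hex-5-ynoate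
Product: 8 (4S)-4-[3-(trimethylsilyl)prop-2-yn-1-yl]oxolan-2-one, via hydroxy ester 7 (not isolated)
Conditions: LiBH4, MeOH (1 equiv), THF, 0 °C; then TsOH·H2O (cat.), toluene, 60 °C
Reagents that add atoms: none
Why: LiBH4 reduces the imide carbonyl in preference to the tert-butyl ester and releases the auxiliary for recovery; acid then closes the γ-lactone with loss of tert-butanol. The stereocentre of 7 is not α to a carbonyl and cannot epimerise.

Step 4
Reactants: 8 (4S)-4-[3-(trimethylsilyl)prop-2-yn-1-yl]oxolan-2-one; 9 3-benzyloxy-4-methoxybenzaldehyde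
Product: 10 (3R,4S)-3-[(3-benzyloxy-4-methoxyphenyl)(hydroxy)methyl]-4-[3-(trimethylsilyl)prop-2-yn-1-yl]oxolan-2-one (both carbinol epimers)
Conditions: LiN(i-Pr)2, THF, −78 °C; then 9; aq NH4Cl
Reagents that add atoms: none
Why: Aldol addition of the lithium enolate of a β-substituted butyrolactone; the aldehyde approaches anti to the C4 side chain, which gives the 3,4-trans lactone (C3 = R). The carbinol centre forms as a mixture, which is harmless because it is ionised in step 6.

Step 5
Reactants: 10 (3R,4S)-3-[(3-benzyloxy-4-methoxyphenyl)(hydroxy)methyl]-4-[3-(trimethylsilyl)prop-2-yn-1-yl]oxolan-2-one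
Product: 12 (2S,3S)-2-[(3-benzyloxy-4-methoxyphenyl)(hydroxy)methyl]-3-(prop-2-yn-1-yl)butane-1,4-diol, via silylated triol 11 (not isolated)
Conditions: LiAlH4, THF, 0 °C; then MeOH, aq NaOH, rt
Reagents that add atoms: none
Why: LiAlH4 reduces the lactone to the 1,4-diol without touching the isolated alkyne, and methanolic hydroxide in the work-up cleaves the C(sp)–Si bond, so the terminal alkyne needed in step 8 is freed without a separate step.

Step 6
Reactants: 12 (2S,3S)-2-[(3-benzyloxy-4-methoxyphenyl)(hydroxy)methyl]-3-(prop-2-yn-1-yl)butane-1,4-diol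
Product: 13 [(2R,3S,4S)-2-(3-benzyloxy-4-methoxyphenyl)-4-(prop-2-yn-1-yl)oxolan-3-yl]methanol
Conditions: camphorsulfonic acid (10 mol %), CH2Cl2, 0 °C → rt
Reagents that add atoms: none
Why: Acid-catalysed dehydrative cyclisation (SN1): the para-methoxybenzylic cation is captured 5-exo by the 1,4-related primary hydroxyl (oxetane formation by the other hydroxyl does not compete), and reversible ionisation should deliver the 2,3-trans ring, with C3 and C4 untouched and cis. No aromatic nucleophile is present at this stage, so Friedel–Crafts capture cannot occur.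

Step 7
Reactants: 13 [(2R,3S,4S)-2-(3-benzyloxy-4-methoxyphenyl)-4-(prop-2-yn-1-yl)oxolan-3-yl]methanol
Product: 14 tert-butyl{[(2R,3S,4S)-2-(3-benzyloxy-4-methoxyphenyl)-4-(prop-2-yn-1-yl)oxolan-3-yl]methoxy}dimethylsilane
Conditions: t-BuMe2SiCl, imidazole, DMF, rt
Reagents that add atoms: tert-butyldimethylsilyl chloride, CC(C)(C)[Si](C)(C)Cl
Why: Standard silylation of the only hydroxyl; the free alcohol would be acylated in step 8 and would intercept ketenes in step 15.

Step 8
Reactants: 14 tert-butyl{[(2R,3S,4S)-2-(3-benzyloxy-4-methoxyphenyl)-4-(prop-2-yn-1-yl)oxolan-3-yl]methoxy}dimethylsilane; 15 trichloroacetyl chloride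
Product: 17 4,4-dichloro-3-{[(2R,3S,4S)-2-(3-benzyloxy-4-methoxyphenyl)-3-(tert-butyldimethylsilyloxymethyl)oxolan-4-yl]methyl}cyclobut-2-en-1-one, via dichloroketene 16 (not isolated)
Conditions: Zn(Cu), Et2O/1,2-dimethoxyethane, rt, slow addition of 15
Reagents that add atoms: none
Why: [2+2] cycloaddition of dichloroketene with a terminal alkyne; the unsubstituted alkyne carbon bonds to the ketene carbonyl carbon, which gives the 3-substituted 4,4-dichlorocyclobutenone. Dimethoxyethane binds ZnCl2 so that the silyl ether and the benzylic ether do not meet a free Lewis acid.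

Step 9
Reactants: 17 4,4-dichloro-3-{[(2R,3S,4S)-2-(3-benzyloxy-4-methoxyphenyl)-3-(tert-butyldimethylsilyloxymethyl)oxolan-4-yl]methyl}cyclobut-2-en-1-one
Product: 18 3-{[(2R,3S,4S)-2-(3-benzyloxy-4-methoxyphenyl)-3-(tert-butyldimethylsilyloxymethyl)oxolan-4-yl]methyl}cyclobut-2-en-1-one
Conditions: Zn, AcOH, Me2NCH2CH2NMe2, EtOH, 0 °C
Reagents that add atoms: none
Why: Reductive dechlorination with zinc in buffered acetic acid, the usual second stage of the dichloroketene route to cyclobutenones. Low temperature and the amine buffer guard against double-bond migration and ring opening.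

Step 10
Reactants: 19 4-benzyloxy-3-methoxybenzaldehyde; 20 4-vinyl-1,3-dioxolan-2-one (racemic)
Product: 21 (1S,2R)-1-(4-benzyloxy-3-methoxyphenyl)-2-vinylpropane-1,3-diol
Conditions: [Ir(cod)Cl]2 (2.5 mol %), (S)-SEGPHOS (5 mol %), 4-cyano-3-nitrobenzoic acid (10 mol %), K3PO4 (5 mol %), i-PrOH (2 equiv), THF, 60 °C
Reagents that add atoms: none
Why: Iridium-catalysed transfer-hydrogenative carbonyl (hydroxymethyl)allylation: ionisation of 20 with loss of CO2 gives a (hydroxymethyl)allyl iridium species whose (E)-σ-allyl form adds to the aldehyde through a closed chair transition state, so the anti diol results, and the chiral bisphosphine selects the aldehyde face. Both stereocentres are set here; C2 (R) becomes C3 of the dihydrobenzofuran.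

Step 11
Reactants: 21 (1S,2R)-1-(4-benzyloxy-3-methoxyphenyl)-2-vinylpropane-1,3-diol
Product: 22 (4S,5R)-4-(4-benzyloxy-3-methoxyphenyl)-2,2-dimethyl-5-vinyl-1,3-dioxane
Conditions: Me2C(OMe)2, pyridinium tosylate (cat.), CH2Cl2, rt
Reagents that add atoms: 2,2-dimethoxypropane, COC(C)(C)OC
Why: Acetonide formation by transketalisation under a weak acid; it ties both hydroxyls into one group that is stable to ozone, organolithiums and heat. The anti diol gives the cis-4,5-disubstituted dioxane.

Step 12
Reactants: 22 (4S,5R)-4-(4-benzyloxy-3-methoxyphenyl)-2,2-dimethyl-5-vinyl-1,3-dioxane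
Product: 24 (4S,5R)-4-(4-benzyloxy-3-methoxyphenyl)-2,2-dimethyl-1,3-dioxane-5-carbaldehyde, via ozonide 23 (not isolated)
Conditions: O3 (limited, Sudan red 7B end-point), CH2Cl2, −78 °C; then PPh3, −78 °C → rt
Reagents that add atoms: ozone, [O-][O+]=O
Why: Ozonolysis of the terminal vinyl group with reductive work-up; the alkene reacts much faster than the dialkoxybenzene ring when ozone is limited by an indicator dye. Neutral work-up and immediate use should keep the aldehyde from epimerising at C5.

Step 13
Reactants: 24 (4S,5R)-4-(4-benzyloxy-3-methoxyphenyl)-2,2-dimethyl-1,3-dioxane-5-carbaldehyde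
Product: 25 (4S,5R)-4-(4-benzyloxy-3-methoxyphenyl)-5-(2,2-dibromovinyl)-2,2-dimethyl-1,3-dioxane
Conditions: CBr4, PPh3, Et3N, CH2Cl2, 0 °C
Reagents that add atoms: carbon tetrabromide, BrC(Br)(Br)Br
Why: First stage of the Corey–Fuchs homologation, a Wittig-type dibromo-olefination. The ylide is a weak base, so the α-stereocentre should survive, which a carbonate-mediated diazophosphonate homologation would not guarantee.

Step 14
Reactants: 25 (4S,5R)-4-(4-benzyloxy-3-methoxyphenyl)-5-(2,2-dibromovinyl)-2,2-dimethyl-1,3-dioxane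
Product: 28 (4S,5R)-4-(4-benzyloxy-3-methoxyphenyl)-2,2-dimethyl-5-[(triisopropylsilyloxy)ethynyl]-1,3-dioxane, via lithium acetylide 26 (not isolated), via lithium ynolate 27 (not isolated)
Conditions: n-BuLi (2.0 equiv), THF, −78 °C; LiOOt-Bu (from t-BuOOH and LiN(SiMe3)2), −78 → 0 °C; i-Pr3SiOTf, −78 °C
Reagents that add atoms: tert-butyl hydroperoxide (as its lithium salt), CC(C)(C)OO; triisopropylsilyl trifluoromethanesulfonate, CC(C)[Si](C(C)C)(C(C)C)OS(=O)(=O)C(F)(F)F
Why: Second stage of the Corey–Fuchs sequence (bromine–lithium exchange, Fritsch–Buttenberg–Wiechell shift, deprotonation) gives the lithium acetylide, which takes up electrophilic oxygen from lithium tert-butyl peroxide to form the ynolate; the bulky silyl triflate then reacts at oxygen. Each stage is known chemistry of lithium acetylides and ynolates, and no stereocentre is acidified.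

Step 15
Reactants: 18 3-{[(2R,3S,4S)-2-(3-benzyloxy-4-methoxyphenyl)-3-(tert-butyldimethylsilyloxymethyl)oxolan-4-yl]methyl}cyclobut-2-en-1-one; 28 (4S,5R)-4-(4-benzyloxy-3-methoxyphenyl)-2,2-dimethyl-5-[(triisopropylsilyloxy)ethynyl]-1,3-dioxane
Product: 32 2-[(4S,5R)-4-(4-benzyloxy-3-methoxyphenyl)-2,2-dimethyl-1,3-dioxan-5-yl]-5-{[(2R,3S,4S)-2-(3-benzyloxy-4-methoxyphenyl)-3-(tert-butyldimethylsilyloxymethyl)oxolan-4-yl]methyl}-3-(triisopropylsilyloxy)phenol, via vinylketene 29 (not isolated), via vinylcyclobutenone 30 (not isolated), via dienylketene 31 (not isolated)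
Conditions: 28 (1.2 equiv), toluene, 80 °C, then 110 °C
Reagents that add atoms: none
Why: Danheiser benzannulation: thermal 4π electrocyclic opening of 18 gives vinylketene 29, whose ketene C=C adds [2+2] to the electron-rich siloxyalkyne, the electrophilic ketene carbon bonding to the alkyne carbon remote from oxygen, to give 30. 4π opening of 30 to dienylketene 31, 6π disrotatory electrocyclisation and tautomerisation of the cyclohexadienone then give the phenol. The benzene ring is closed by this pericyclic cascade, with C7a–C3a and C4–C5 formed in the [2+2] step and C7a–C7 in the 6π electrocyclisation. The closest known reaction is the benzannulation of 3-alkylcyclobutenones with trialkylsilyloxyalkynes to 3-silyloxyphenols. No stereocentre is formed, and the existing ones should be safe because the medium is neutral and the propargylic C–H of 28 is never deprotonated. The selectivity needed is the regiochemistry of the ketene–alkyne cycloaddition, which is secured by the polarisation of the ynol ether and places the dioxanyl carbon between the two oxygens. Neither partner has a free hydroxyl to intercept the ketenes, and the small excess of 28 limits acylation of the product phenol by 29.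

Step 16
Reactants: 32 2-[(4S,5R)-4-(4-benzyloxy-3-methoxyphenyl)-2,2-dimethyl-1,3-dioxan-5-yl]-5-{[(2R,3S,4S)-2-(3-benzyloxy-4-methoxyphenyl)-3-(tert-butyldimethylsilyloxymethyl)oxolan-4-yl]methyl}-3-(triisopropylsilyloxy)phenol
Product: 33 [(2S,3R)-2-(4-benzyloxy-3-methoxyphenyl)-6-{[(2R,3S,4S)-2-(3-benzyloxy-4-methoxyphenyl)-3-(tert-butyldimethylsilyloxymethyl)oxolan-4-yl]methyl}-4-(triisopropylsilyloxy)-2,3-dihydro-1-benzofuran-3-yl]methanol
Conditions: BF3·OEt2 (0.3 equiv), CH2Cl2, −78 → −40 °C; Et3N quench
Reagents that add atoms: none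
Why: Lewis-acid-promoted SN1 substitution: the acetal oxygen on C4 of the dioxane is activated, the para-benzyloxybenzylic cation is captured 5-exo by the neighbouring phenol, acetone is lost and the primary hydroxyl is released. The aryl group should settle trans to the C3 substituent, the kinetically and thermodynamically favoured arrangement, so C2 (S) is controlled by C3. Low temperature and an aprotic medium are chosen because an ion pair formed from the tetrahydrofuran should return to the ether faster than the central ring can capture it.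

Step 17
Reactants: 33 [(2S,3R)-2-(4-benzyloxy-3-methoxyphenyl)-6-{[(2R,3S,4S)-2-(3-benzyloxy-4-methoxyphenyl)-3-(tert-butyldimethylsilyloxymethyl)oxolan-4-yl]methyl}-4-(triisopropylsilyloxy)-2,3-dihydro-1-benzofuran-3-yl]methanol
Product: 34 (2S,3R)-2-(4-benzyloxy-3-methoxyphenyl)-6-{[(2R,3S,4S)-2-(3-benzyloxy-4-methoxyphenyl)-3-(hydroxymethyl)oxolan-4-yl]methyl}-3-(hydroxymethyl)-2,3-dihydro-1-benzofuran-4-ol
Conditions: Bu4NF, THF, 0 °C → rt
Reagents that add atoms: none
Why: Fluoride cleaves the aryl triisopropylsilyl ether and the primary tert-butyldimethylsilyl ether; nothing else in 33 is fluoride-labile.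

Step 18
Reactants: 34 (2S,3R)-2-(4-benzyloxy-3-methoxyphenyl)-6-{[(2R,3S,4S)-2-(3-benzyloxy-4-methoxyphenyl)-3-(hydroxymethyl)oxolan-4-yl]methyl}-3-(hydroxymethyl)-2,3-dihydro-1-benzofuran-4-ol
Product: 35 [(2S,3R)-2-(4-benzyloxy-3-methoxyphenyl)-6-{[(2R,3S,4S)-2-(3-benzyloxy-4-methoxyphenyl)-3-(hydroxymethyl)oxolan-4-yl]methyl}-4-methoxy-2,3-dihydro-1-benzofuran-3-yl]methanol
Conditions: MeI, K2CO3, acetone, rt
Reagents that add atoms: iodomethane, CI
Why: Williamson methylation under carbonate: only the phenol, the single acidic hydroxyl, is deprotonated, so the two primary alcohols stay free.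

Step 19
Reactants: 35 [(2S,3R)-2-(4-benzyloxy-3-methoxyphenyl)-6-{[(2R,3S,4S)-2-(3-benzyloxy-4-methoxyphenyl)-3-(hydroxymethyl)oxolan-4-yl]methyl}-4-methoxy-2,3-dihydro-1-benzofuran-3-yl]methanol
Product: 36 [(2S,3R)-2-(4-hydroxy-3-methoxyphenyl)-6-{[(2R,3S,4S)-2-(3-hydroxy-4-methoxyphenyl)-3-(hydroxymethyl)oxolan-4-yl]methyl}-4-methoxy-2,3-dihydro-1-benzofuran-3-yl]methanol (CNP0242386.1)
Conditions: H2 (1 atm), Pd/C (10 %), EtOAc, rt, stopped at consumption of 35
Reagents that add atoms: none
Why: Hydrogenolysis of aryl benzyl ethers, which should be much faster than cleavage of the two cyclic benzylic ethers. A neutral solvent, a low catalyst loading and a short reaction time protect the ring C–O bonds.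

## Compound list

1 | 5-(trimethylsilyl)pent-4-ynoic acid | C[Si](C)(C)C#CCCC(=O)O | starting material
2 | (4R)-4-benzyl-1,3-oxazolidin-2-one | O=C1N[C@H](Cc2ccccc2)CO1 | starting material
3 | 5-(trimethylsilyl)pent-4-ynoic pivalic anhydride | C[Si](C)(C)C#CCCC(=O)OC(=O)C(C)(C)C | intermediate (not isolated)
4 | (4R)-4-benzyl-3-[5-(trimethylsilyl)pent-4-ynoyl]-1,3-oxazolidin-2-one | C[Si](C)(C)C#CCCC(=O)N1C(=O)OC[C@H]1Cc1ccccc1 | intermediate
5 | tert-butyl bromoacetate | CC(C)(C)OC(=O)CBr | starting material
6 | tert-butyl (3S)-3-{[(4R)-4-benzyl-2-oxo-1,3-oxazolidin-3-yl]carbonyl}-6-(trimethylsilyl)hex-5-ynoate | CC(C)(C)OC(=O)C[C@H](CC#C[Si](C)(C)C)C(=O)N1C(=O)OC[C@H]1Cc1ccccc1 | intermediate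
7 | tert-butyl (3S)-3-(hydroxymethyl)-6-(trimethylsilyl)hex-5-ynoate | CC(C)(C)OC(=O)C[C@H](CC#C[Si](C)(C)C)CO | intermediate (not isolated)
8 | (4S)-4-[3-(trimethylsilyl)prop-2-yn-1-yl]oxolan-2-one | O=C1C[C@H](CC#C[Si](C)(C)C)CO1 | intermediate
9 | 3-benzyloxy-4-methoxybenzaldehyde (O-benzylisovanillin) | COc1ccc(C=O)cc1OCc1ccccc1 | starting material
10 | (3R,4S)-3-[(3-benzyloxy-4-methoxyphenyl)(hydroxy)methyl]-4-[3-(trimethylsilyl)prop-2-yn-1-yl]oxolan-2-one, carbinol epimers | O=C1OC[C@@H](CC#C[Si](C)(C)C)[C@@H]1C(O)c1ccc(OC)c(OCc2ccccc2)c1 | intermediate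
11 | (2S,3S)-2-[(3-benzyloxy-4-methoxyphenyl)(hydroxy)methyl]-3-[3-(trimethylsilyl)prop-2-yn-1-yl]butane-1,4-diol, carbinol epimers | OC[C@@H](CC#C[Si](C)(C)C)[C@@H](CO)C(O)c1ccc(OC)c(OCc2ccccc2)c1 | intermediate (not isolated)
12 | (2S,3S)-2-[(3-benzyloxy-4-methoxyphenyl)(hydroxy)methyl]-3-(prop-2-yn-1-yl)butane-1,4-diol, carbinol epimers | OC[C@@H](CC#C)[C@@H](CO)C(O)c1ccc(OC)c(OCc2ccccc2)c1 | intermediate
13 | [(2R,3S,4S)-2-(3-benzyloxy-4-methoxyphenyl)-4-(prop-2-yn-1-yl)oxolan-3-yl]methanol (2,3-trans, 3,4-cis) | COc1ccc([C@@H]2OC[C@@H](CC#C)[C@H]2CO)cc1OCc1ccccc1 | intermediate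
14 | tert-butyl{[(2R,3S,4S)-2-(3-benzyloxy-4-methoxyphenyl)-4-(prop-2-yn-1-yl)oxolan-3-yl]methoxy}dimethylsilane | COc1ccc([C@@H]2OC[C@@H](CC#C)[C@H]2CO[Si](C)(C)C(C)(C)C)cc1OCc1ccccc1 | intermediate
15 | trichloroacetyl chloride | ClC(=O)C(Cl)(Cl)Cl | starting material
16 | dichloroketene | ClC(Cl)=C=O | intermediate (not isolated)
17 | 4,4-dichloro-3-{[(2R,3S,4S)-2-(3-benzyloxy-4-methoxyphenyl)-3-(tert-butyldimethylsilyloxymethyl)oxolan-4-yl]methyl}cyclobut-2-en-1-one | COc1ccc([C@@H]2OC[C@@H](CC3=CC(=O)C3(Cl)Cl)[C@H]2CO[Si](C)(C)C(C)(C)C)cc1OCc1ccccc1 | intermediate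
18 | 3-{[(2R,3S,4S)-2-(3-benzyloxy-4-methoxyphenyl)-3-(tert-butyldimethylsilyloxymethyl)oxolan-4-yl]methyl}cyclobut-2-en-1-one | COc1ccc([C@@H]2OC[C@@H](CC3=CC(=O)C3)[C@H]2CO[Si](C)(C)C(C)(C)C)cc1OCc1ccccc1 | intermediate (key-step precursor)
19 | 4-benzyloxy-3-methoxybenzaldehyde (O-benzylvanillin) | COc1cc(C=O)ccc1OCc1ccccc1 | starting material
20 | 4-vinyl-1,3-dioxolan-2-one (racemic) | C=CC1COC(=O)O1 | starting material
21 | (1S,2R)-1-(4-benzyloxy-3-methoxyphenyl)-2-vinylpropane-1,3-diol (anti) | C=C[C@H](CO)[C@H](O)c1ccc(OCc2ccccc2)c(OC)c1 | intermediate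
22 | (4S,5R)-4-(4-benzyloxy-3-methoxyphenyl)-2,2-dimethyl-5-vinyl-1,3-dioxane (cis) | C=C[C@@H]1COC(C)(C)O[C@@H]1c1ccc(OCc2ccccc2)c(OC)c1 | intermediate
23 | 3-[(4S,5R)-4-(4-benzyloxy-3-methoxyphenyl)-2,2-dimethyl-1,3-dioxan-5-yl]-1,2,4-trioxolane (ozonide, epimers at the trioxolane carbon) | C1OC(OO1)[C@@H]1COC(C)(C)O[C@@H]1c1ccc(OCc2ccccc2)c(OC)c1 | intermediate (not isolated)
24 | (4S,5R)-4-(4-benzyloxy-3-methoxyphenyl)-2,2-dimethyl-1,3-dioxane-5-carbaldehyde (cis) | O=C[C@@H]1COC(C)(C)O[C@@H]1c1ccc(OCc2ccccc2)c(OC)c1 | intermediate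
25 | (4S,5R)-4-(4-benzyloxy-3-methoxyphenyl)-5-(2,2-dibromovinyl)-2,2-dimethyl-1,3-dioxane | BrC(Br)=C[C@@H]1COC(C)(C)O[C@@H]1c1ccc(OCc2ccccc2)c(OC)c1 | intermediate
26 | lithium acetylide of (4S,5R)-4-(4-benzyloxy-3-methoxyphenyl)-5-ethynyl-2,2-dimethyl-1,3-dioxane | [Li]C#C[C@@H]1COC(C)(C)O[C@@H]1c1ccc(OCc2ccccc2)c(OC)c1 | intermediate (not isolated)
27 | lithium ynolate, lithium 2-[(4S,5R)-4-(4-benzyloxy-3-methoxyphenyl)-2,2-dimethyl-1,3-dioxan-5-yl]ethynolate | [Li]OC#C[C@@H]1COC(C)(C)O[C@@H]1c1ccc(OCc2ccccc2)c(OC)c1 | intermediate (not isolated)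
28 | (4S,5R)-4-(4-benzyloxy-3-methoxyphenyl)-2,2-dimethyl-5-[(triisopropylsilyloxy)ethynyl]-1,3-dioxane (cis) | CC(C)[Si](C(C)C)(C(C)C)OC#C[C@@H]1COC(C)(C)O[C@@H]1c1ccc(OCc2ccccc2)c(OC)c1 | intermediate (key-step precursor)
29 | vinylketene, 3-{[(2R,3S,4S)-2-(3-benzyloxy-4-methoxyphenyl)-3-(tert-butyldimethylsilyloxymethyl)oxolan-4-yl]methyl}buta-1,3-dien-1-one | COc1ccc([C@@H]2OC[C@@H](CC(=C)C=C=O)[C@H]2CO[Si](C)(C)C(C)(C)C)cc1OCc1ccccc1 | intermediate (not isolated)
30 | 2-(dioxanyl)-3-(triisopropylsilyloxy)-4-[1-(oxolanylmethyl)vinyl]cyclobut-2-en-1-one (epimers at ring C4) | COc1ccc([C@@H]2OC[C@@H](CC(=C)C3C(=O)C([C@@H]4COC(C)(C)O[C@@H]4c4ccc(OCc5ccccc5)c(OC)c4)=C3O[Si](C(C)C)(C(C)C)C(C)C)[C@H]2CO[Si](C)(C)C(C)(C)C)cc1OCc1ccccc1 | intermediate (not isolated)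
31 | dienylketene, 2-(dioxanyl)-3-(triisopropylsilyloxy)-5-(oxolanylmethyl)hexa-1,3,5-trien-1-one with the ketene carbon and the vinyl group cis on the central double bond | COc1ccc([C@@H]2OC[C@@H](CC(=C)/C=C(O[Si](C(C)C)(C(C)C)C(C)C)\C([C@@H]3COC(C)(C)O[C@@H]3c3ccc(OCc4ccccc4)c(OC)c3)=C=O)[C@H]2CO[Si](C)(C)C(C)(C)C)cc1OCc1ccccc1 | intermediate (not isolated)
32 | 2-[(4S,5R)-4-(4-benzyloxy-3-methoxyphenyl)-2,2-dimethyl-1,3-dioxan-5-yl]-5-{[(2R,3S,4S)-2-(3-benzyloxy-4-methoxyphenyl)-3-(tert-butyldimethylsilyloxymethyl)oxolan-4-yl]methyl}-3-(triisopropylsilyloxy)phenol | COc1ccc([C@@H]2OC[C@@H](Cc3cc(O)c([C@@H]4COC(C)(C)O[C@@H]4c4ccc(OCc5ccccc5)c(OC)c4)c(O[Si](C(C)C)(C(C)C)C(C)C)c3)[C@H]2CO[Si](C)(C)C(C)(C)C)cc1OCc1ccccc1 | intermediate (key-step product)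
33 | [(2S,3R)-2-(4-benzyloxy-3-methoxyphenyl)-6-{[(2R,3S,4S)-2-(3-benzyloxy-4-methoxyphenyl)-3-(tert-butyldimethylsilyloxymethyl)oxolan-4-yl]methyl}-4-(triisopropylsilyloxy)-2,3-dihydro-1-benzofuran-3-yl]methanol | COc1ccc([C@@H]2OC[C@@H](Cc3cc(O[Si](C(C)C)(C(C)C)C(C)C)c4c(c3)O[C@H](c3ccc(OCc5ccccc5)c(OC)c3)[C@H]4CO)[C@H]2CO[Si](C)(C)C(C)(C)C)cc1OCc1ccccc1 | intermediate
34 | (2S,3R)-2-(4-benzyloxy-3-methoxyphenyl)-6-{[(2R,3S,4S)-2-(3-benzyloxy-4-methoxyphenyl)-3-(hydroxymethyl)oxolan-4-yl]methyl}-3-(hydroxymethyl)-2,3-dihydro-1-benzofuran-4-ol | COc1ccc([C@@H]2OC[C@@H](Cc3cc(O)c4c(c3)O[C@H](c3ccc(OCc5ccccc5)c(OC)c3)[C@H]4CO)[C@H]2CO)cc1OCc1ccccc1 | intermediate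
35 | [(2S,3R)-2-(4-benzyloxy-3-methoxyphenyl)-6-{[(2R,3S,4S)-2-(3-benzyloxy-4-methoxyphenyl)-3-(hydroxymethyl)oxolan-4-yl]methyl}-4-methoxy-2,3-dihydro-1-benzofuran-3-yl]methanol | COc1ccc([C@@H]2OC[C@@H](Cc3cc(OC)c4c(c3)O[C@H](c3ccc(OCc5ccccc5)c(OC)c3)[C@H]4CO)[C@H]2CO)cc1OCc1ccccc1 | intermediate
36 | [(2S,3R)-2-(4-hydroxy-3-methoxyphenyl)-6-{[(2R,3S,4S)-2-(3-hydroxy-4-methoxyphenyl)-3-(hydroxymethyl)oxolan-4-yl]methyl}-4-methoxy-2,3-dihydro-1-benzofuran-3-yl]methanol (CNP0242386.1) | COc1ccc([C@@H]2OC[C@@H](Cc3cc(OC)c4c(c3)O[C@H](c3ccc(O)c(OC)c3)[C@H]4CO)[C@H]2CO)cc1O | target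

## Step count and risk

Total step count: 19. Longest linear sequence: 14 steps (steps 1–9, then 15–19); the alkyne branch (steps 10–14) is 5 steps.

Least certain steps:

Step 15 (key step). The likely failure is a slow [2+2] union, because the siloxyalkyne is branched next to the triple bond. That would let the vinylketene dimerise or acylate the product phenol, and prolonged heating would degrade the acid- and heat-sensitive ynol ether before it is consumed. Fallback, from 18 back to 32: 18 is opened thermally in aqueous dioxane at 80 °C so that the vinylketene is hydrated to the but-3-enoic acid F1. 1-Chloro-N,N,2-trimethylprop-1-en-1-amine converts it under neutral conditions into the acid chloride F2. F2 is added slowly to 28 and Et3N in toluene at 0–25 °C, so that 29 is formed by dehydrochlorination in the presence of the alkyne and adds at once. Brief heating to 80–110 °C after 28 is consumed completes 30 → 31 → 32.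

Step 16. The likely failure is ionisation of the tetrahydrofuran benzylic ether alongside the dioxane, followed by irreversible Friedel–Crafts capture of that cation by C5 or C7 of the central ring (tetralin formation). The two benzylic positions have nearly the same electronic activation. Fallback, from 32 back to 34, without an ionising acid: methanolysis with pyridinium tosylate removes the acetonide and the primary silyl ether to give the phenol tetraol F3. The phenol and both primary hydroxyls are silylated with t-BuMe2SiCl and imidazole at 0 °C, leaving the hindered benzylic hydroxyl free, to give the tris(silyl ether) F4. MsCl and Et3N convert the benzylic alcohol under basic conditions into the benzylic chloride F5. Bu4NF then removes all four silyl groups, and a phenoxide of the central ring (either one, since they are equivalent by position) displaces chloride 5-exo to give 34. The trans ring is expected because the chloride of this para-alkoxybenzylic system epimerises readily and closes through the less crowded transition state.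

Step 19. The likely failure is over-reduction: hydrogenolysis of the benzylic aryl ether bond O1–C2 of the dihydrobenzofuran, which resembles a benzyl aryl ether, and more slowly of the tetrahydrofuran. Fallback, from 32 back to 36, with debenzylation moved ahead of the ring closure. The free phenol of 32 is methylated (MeI, K2CO3) to the anisole F6; this is allowed because the two oxygens of the central ring are equivalent by position. Hydrogenolysis (H2, Pd/C) gives the bisphenol F7 while the only benzylic C–O bonds present are of the less labile dialkyl type. Bu4NF gives the triphenol F8. Dilute aqueous acetic acid then closes the dihydrobenzofuran through the para-hydroxybenzylic, quinone-methide-like cation to give 36 with loss of acetone; this needs far milder acid than step 16.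

Step 14. The likely failures are incomplete oxygen transfer to the acetylide in the presence of the lithium bromide and butyl bromide left from the first stage, silylation on carbon, and hydrolysis of the ynol ether during isolation. Fallback, from 24 back to 27 and so to 28, by the Kowalski ester homologation: Pinnick oxidation (NaClO2, NaH2PO4, 2-methylbut-2-ene) gives the carboxylic acid F9; Me3SiCHN2 in methanol gives the methyl ester F10; LiCHBr2 at −78 °C, then LiN(SiMe3)2 and n-BuLi with warming, rearrange the adduct to the ynolate 27, which is silylated as in step 14.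

Step 10. The likely failures are low conversion of the electron-rich aldehyde and insufficient anti or facial selectivity; the sense of induction also rests on the stated assumption. Fallback, from 19 back to 21, by an auxiliary-controlled aldol. The boron dienolate of the crotonyl imide F11 (Bu2BOTf, Et3N, CH2Cl2, −78 °C) adds to 19 at its α-carbon through a Zimmerman–Traxler transition state to give the α-vinyl syn-aldol F12 (2S,3S), which has the same relative and absolute configuration as 21. LiBH4 then reduces the imide to 21 and returns the auxiliary.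

## Further compounds

F1 | step 15 | 3-{[(2R,3S,4S)-2-(3-benzyloxy-4-methoxyphenyl)-3-(tert-butyldimethylsilyloxymethyl)oxolan-4-yl]methyl}but-3-enoic acid | COc1ccc([C@@H]2OC[C@@H](CC(=C)CC(=O)O)[C@H]2CO[Si](C)(C)C(C)(C)C)cc1OCc1ccccc1
F2 | step 15 | 3-{[(2R,3S,4S)-2-(3-benzyloxy-4-methoxyphenyl)-3-(tert-butyldimethylsilyloxymethyl)oxolan-4-yl]methyl}but-3-enoyl chloride | COc1ccc([C@@H]2OC[C@@H](CC(=C)CC(=O)Cl)[C@H]2CO[Si](C)(C)C(C)(C)C)cc1OCc1ccccc1
F3 | step 16 | (1S,2R)-1-(4-benzyloxy-3-methoxyphenyl)-2-[2-hydroxy-4-{[(2R,3S,4S)-2-(3-benzyloxy-4-methoxyphenyl)-3-(hydroxymethyl)oxolan-4-yl]methyl}-6-(triisopropylsilyloxy)phenyl]propane-1,3-diol | COc1ccc([C@@H]2OC[C@@H](Cc3cc(O)c([C@H](CO)[C@H](O)c4ccc(OCc5ccccc5)c(OC)c4)c(O[Si](C(C)C)(C(C)C)C(C)C)c3)[C@H]2CO)cc1OCc1ccccc1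
F4 | step 16 | tris(tert-butyldimethylsilyl) ether of F3 at the phenol and both primary hydroxyls, benzylic hydroxyl free | COc1ccc([C@@H]2OC[C@@H](Cc3cc(O[Si](C)(C)C(C)(C)C)c([C@H](CO[Si](C)(C)C(C)(C)C)[C@H](O)c4ccc(OCc5ccccc5)c(OC)c4)c(O[Si](C(C)C)(C(C)C)C(C)C)c3)[C@H]2CO[Si](C)(C)C(C)(C)C)cc1OCc1ccccc1
F5 | step 16 | benzylic chloride from F4 (epimers at the C–Cl carbon) | COc1ccc([C@@H]2OC[C@@H](Cc3cc(O[Si](C)(C)C(C)(C)C)c([C@H](CO[Si](C)(C)C(C)(C)C)C(Cl)c4ccc(OCc5ccccc5)c(OC)c4)c(O[Si](C(C)C)(C(C)C)C(C)C)c3)[C@H]2CO[Si](C)(C)C(C)(C)C)cc1OCc1ccccc1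
F6 | step 19 | methyl ether of 32 at the free phenol | COc1ccc([C@@H]2OC[C@@H](Cc3cc(OC)c([C@@H]4COC(C)(C)O[C@@H]4c4ccc(OCc5ccccc5)c(OC)c4)c(O[Si](C(C)C)(C(C)C)C(C)C)c3)[C@H]2CO[Si](C)(C)C(C)(C)C)cc1OCc1ccccc1
F7 | step 19 | bisphenol from F6 after removal of both benzyl groups | COc1ccc([C@@H]2OC[C@@H](Cc3cc(OC)c([C@@H]4COC(C)(C)O[C@@H]4c4ccc(O)c(OC)c4)c(O[Si](C(C)C)(C(C)C)C(C)C)c3)[C@H]2CO[Si](C)(C)C(C)(C)C)cc1O
F8 | step 19 | triphenol from F7 after removal of both silyl groups, acetonide intact | COc1ccc([C@@H]2OC[C@@H](Cc3cc(OC)c([C@@H]4COC(C)(C)O[C@@H]4c4ccc(O)c(OC)c4)c(O)c3)[C@H]2CO)cc1O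
F9 | step 14 | (4S,5R)-4-(4-benzyloxy-3-methoxyphenyl)-2,2-dimethyl-1,3-dioxane-5-carboxylic acid | OC(=O)[C@@H]1COC(C)(C)O[C@@H]1c1ccc(OCc2ccccc2)c(OC)c1
F10 | step 14 | methyl (4S,5R)-4-(4-benzyloxy-3-methoxyphenyl)-2,2-dimethyl-1,3-dioxane-5-carboxylate | COC(=O)[C@@H]1COC(C)(C)O[C@@H]1c1ccc(OCc2ccccc2)c(OC)c1
F11 | step 10 | (4S)-4-benzyl-3-[(E)-but-2-enoyl]-1,3-oxazolidin-2-one | C/C=C/C(=O)N1C(=O)OC[C@@H]1Cc1ccccc1
F12 | step 10 | (4S)-4-benzyl-3-[(2S,3S)-3-(4-benzyloxy-3-methoxyphenyl)-3-hydroxy-2-vinylpropanoyl]-1,3-oxazolidin-2-one | C=C[C@@H]([C@H](O)c1ccc(OCc2ccccc2)c(OC)c1)C(=O)N1C(=O)OC[C@@H]1Cc1ccccc1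
A1 | alternative 1 | trans-3-[aryl(hydroxy)methyl]-4-[aryl-bis(phenylthio)methyl]-5-menthyloxybutyrolactone | O=C1O[C@H](O[C@H]2C[C@@H](C)CC[C@@H]2C(C)C)[C@@H](C(Sc2ccccc2)(Sc2ccccc2)c2cc(OC)c3c(c2)O[C@H](c2ccc(O[Si](C)(C)C(C)(C)C)c(OC)c2)[C@H]3CO[Si](C)(C)C(C)(C)C)[C@@H]1[C@@H](O)c1ccc(OC)c(O[Si](C)(C)C(C)(C)C)c1
A2 | alternative 1 | (5S)-5-[(1S,2R,5S)-menthyloxy]-2(5H)-furanone | O=C1C=C[C@@H](O[C@H]2C[C@@H](C)CC[C@@H]2C(C)C)O1
A3 | alternative 1 | bis(phenylthio)acetal of the (2S,3R)-dihydrobenzofuran-6-carbaldehyde, silyl-protected | c1ccccc1SC(Sc1ccccc1)c1cc(OC)c2c(c1)O[C@H](c1ccc(O[Si](C)(C)C(C)(C)C)c(OC)c1)[C@H]2CO[Si](C)(C)C(C)(C)C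
A4 | alternative 1 | 3-(tert-butyldimethylsilyloxy)-4-methoxybenzaldehyde | COc1ccc(C=O)cc1O[Si](C)(C)C(C)(C)C
A5 | alternative 2 | target as its bis(aryl acetate) | COc1ccc([C@@H]2OC[C@@H](Cc3cc(OC)c4c(c3)O[C@H](c3ccc(OC(C)=O)c(OC)c3)[C@H]4CO)[C@H]2CO)cc1OC(C)=O
A6 | alternative 2 | (2S,3S)-2-(3-acetoxy-4-methoxybenzyl)-3-(dihydrobenzofuran-6-ylmethyl)butane-1,4-diol, aryl acetates on both outer rings | COc1ccc(C[C@H](CO)[C@@H](CO)Cc2cc(OC)c3c(c2)O[C@H](c2ccc(OC(C)=O)c(OC)c2)[C@H]3CO)cc1OC(C)=O
A7 | alternative 3 | methyl (2S,3S)-trans-6-benzyloxy-4-methoxy-2-(3-methoxy-4-triisopropylsilyloxyphenyl)-2,3-dihydrobenzofuran-3-carboxylate | COc1cc(OCc3ccccc3)cc2c1[C@H](C(=O)OC)[C@@H](c1ccc(O[Si](C(C)C)(C(C)C)C(C)C)c(OC)c1)O2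
A8 | alternative 3 | (2S)-7-benzyloxy-5-methoxy-2-(3-methoxy-4-triisopropylsilyloxyphenyl)chroman-4-one | COc1cc(OCc2ccccc2)cc2c1C(=O)C[C@@H](c1ccc(O[Si](C(C)C)(C(C)C)C(C)C)c(OC)c1)O2
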